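**Plan**

- The target is achiral. Retrosynthesis first removes four O-protecting groups (three benzyl, one methyl), then cuts both bonds from ring B to the ketone carbon and to the pyranonyl CH2 at once, leaving 3-methoxybenzyne and a ring-A aryl pyranonylmethyl ketone.
- Feature used: ring B carries its oxygen, the aroyl carbon and the CH2 on three neighbouring carbons (C2, C1, C6), which is the pattern a 3-oxygenated benzyne gives when it inserts into a C(=O)–CH2 bond.
- The ketone is cut between the carbonyl carbon and the CH2, giving a ring-A benzaldehyde and the lithiated 6-methyl group of O-benzyl triacetic acid lactone.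
- Forward: the ring-A aldehyde from 3',5'-dihydroxyacetophenone (reduction, benzylation, formylation), union with the pyranone (vinylogous aldol, oxidation), aryne insertion that places ring B between the two carbons, global deprotection. All three rings are bought; none is built.
- Stereochemistry: none in the target; the carbinol centre of the aldol adduct is racemic and is erased by the oxidation.

Key step: step 7

**Route**

Step 1
Reactants: 1 3',5'-dihydroxyacetophenone
Product: 3 5-ethylbenzene-1,3-diol (5-ethylresorcinol), via 1-(3,5-dihydroxyphenyl)ethanol 2 (not isolated)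
Conditions: H2 (3 bar), Pd/C (10%), HCl (cat.), EtOH, rt
Reagents that add atoms: none
Why: Acid-promoted catalytic hydrogenation reduces the aryl ketone to the benzylic alcohol 2, whose benzylic C–O bond is then hydrogenolysed on the same catalyst (ketone-to-methylene hydrogenolysis), while the phenols and the arene are inert at room temperature.

Step 2
Reactants: 3 5-ethylbenzene-1,3-diol
Product: 4 1,3-bis(benzyloxy)-5-ethylbenzene
Conditions: BnBr (2.3 equiv), K2CO3, DMF, rt → 50 °C
Reagents that add atoms: benzyl bromide, BrCc1ccccc1
Why: Williamson ether synthesis on both phenoxides gives benzyl ethers that should survive the formylation, the lithium amide, the periodinane and the fluoride used later and that fall off together at the end.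

Step 3
Reactants: 4 1,3-bis(benzyloxy)-5-ethylbenzene
Product: 6 2,4-bis(benzyloxy)-6-ethylbenzaldehyde, via aryl iminium chloride 5 (not isolated)
Conditions: POCl3 (1.5 equiv), DMF, 0 → 70 °C; then H2O, 60 °C
Reagents that add atoms: N,N-dimethylformamide, CN(C)C=O; water, O
Why: Vilsmeier–Haack formylation should attack the ring position beside the ethyl group, which is para to one benzyloxy group and ortho to the other and less crowded than the carbon between the two ethers, as is usual for 5-alkylresorcinol diethers, and the iminium salt 5 is hydrolysed on work-up.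

Step 4
Reactants: 7 triacetic acid lactone (4-hydroxy-6-methyl-2H-pyran-2-one)
Product: 8 4-(benzyloxy)-6-methyl-2H-pyran-2-one
Conditions: BnBr (1.1 equiv), K2CO3, DMF, rt
Reagents that add atoms: benzyl bromide, BrCc1ccccc1
Why: O-alkylation (Williamson type) of the vinylogous acid at its 4-oxygen gives the 4-alkoxy-2-pyranone, the normal outcome for triacetic acid lactone with an alkyl halide and carbonate base.

Step 5
Reactants: 8 4-(benzyloxy)-6-methyl-2H-pyran-2-one; 6 2,4-bis(benzyloxy)-6-ethylbenzaldehyde
Product: 10 4-(benzyloxy)-6-{2-[2,4-bis(benzyloxy)-6-ethylphenyl]-2-hydroxyethyl}-2H-pyran-2-one (racemic), via lithiomethylpyranone 9 (not isolated)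
Conditions: LiN(SiMe3)2 (1.1 equiv), THF, −78 °C; then 6, −78 °C; AcOH quench at −78 °C
Reagents that add atoms: none
Why: Vinylogous aldol addition, in which the lithium amide deprotonates the 6-methyl group of the 4-alkoxy-2-pyranone and the dienolate 9 adds through that carbon to the aldehyde; the new carbinol centre is racemic and disappears in step 6.

Step 6
Reactants: 10 4-(benzyloxy)-6-{2-[2,4-bis(benzyloxy)-6-ethylphenyl]-2-hydroxyethyl}-2H-pyran-2-one
Product: 11 4-(benzyloxy)-6-{2-[2,4-bis(benzyloxy)-6-ethylphenyl]-2-oxoethyl}-2H-pyran-2-one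
Conditions: Dess–Martin periodinane, NaHCO3, CH2Cl2, 0 °C → rt
Reagents that add atoms: none
Why: Dess–Martin oxidation converts the secondary benzylic alcohol into the ketone under buffered, near-neutral conditions that should avoid β-elimination to the styrylpyranone and leave the benzyl ethers and the pyranone untouched.

Step 7
Reactants: 11 4-(benzyloxy)-6-{2-[2,4-bis(benzyloxy)-6-ethylphenyl]-2-oxoethyl}-2H-pyran-2-one; 12 3-methoxy-2-(trimethylsilyl)phenyl trifluoromethanesulfonate
Product: 15 4-(benzyloxy)-6-{2-[2,4-bis(benzyloxy)-6-ethylbenzoyl]-3-methoxybenzyl}-2H-pyran-2-one, via 3-methoxybenzyne 13 (not isolated), via cesium benzocyclobutenoxide 14 (not isolated)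
Conditions: 12 (1.0 equiv, slow addition), 11 (1.3 equiv), CsF (2.5 equiv), MeCN, 70–80 °C
Reagents that add atoms: none
Why: Proposed new method: CsF unmasks 3-methoxybenzyne 13 from 12 and also deprotonates the methylene of 11, which is flanked by the aryl ketone and by pyranone C6 and is therefore a vinylogous β-keto ester; the carbanion adds to the aryne carbon remote from the methoxy group. The aryl anion that results sits beside the methoxy-bearing carbon and adds 4-exo-trig to the neighbouring ketone to give cyclobutenoxide 14, which opens across the former C(=O)–CH2 bond to a benzylic anion stabilised by the pyranone and is protonated to 15. The closest known reaction type is the fluoride-mediated acyl-alkylation of arynes by β-keto esters (aryne insertion into a C–C σ-bond), not yet shown with a 4-alkoxy-2-pyranone as the activating group or with a di-ortho-substituted aroyl group. The four-membered ring of 14 is the only ring that closes and it reopens, so 15 has no new ring and no stereocentre. The regiochemistry needed, with the ketone next to the methoxy group and the CH2 one carbon further on, follows from the polarised, distorted aryne, which takes nucleophiles at the carbon meta to oxygen; C-arylation is favoured over O-arylation by the soft aryne, and the ring-A carbonyl, twisted out of conjugation by its two ortho groups, should stay electrophilic enough for the intramolecular capture. Keeping 12 as the limiting component and adding it slowly holds the aryne concentration low, so that the enolate should outcompete [4+2] addition of the aryne to the pyranone diene.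

Step 8
Reactants: 15 4-(benzyloxy)-6-{2-[2,4-bis(benzyloxy)-6-ethylbenzoyl]-3-methoxybenzyl}-2H-pyran-2-one
Product: 16 6-[2-(2-ethyl-4,6-dihydroxybenzoyl)-3-hydroxybenzyl]-4-hydroxy-2H-pyran-2-one (CNP0234555.0)
Conditions: BCl3 (10 equiv), C6HMe5 (10 equiv), CH2Cl2, −78 °C → 0 °C; then H2O
Reagents that add atoms: none
Why: Lewis-acid ether cleavage, in which BCl3 removes the three benzyl groups at low temperature while pentamethylbenzene traps the benzyl cations by Friedel–Crafts alkylation, and on warming cleaves the methyl ether ortho to the ketone through a boron chelate, the borate esters being hydrolysed on aqueous work-up.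

**Compound list**

1 | 3',5'-dihydroxyacetophenone | CC(=O)c1cc(O)cc(O)c1 | starting material
2 | 1-(3,5-dihydroxyphenyl)ethanol (racemic, not isolated) | CC(O)c1cc(O)cc(O)c1 | intermediate
3 | 5-ethylbenzene-1,3-diol (5-ethylresorcinol) | CCc1cc(O)cc(O)c1 | intermediate
4 | 1,3-bis(benzyloxy)-5-ethylbenzene | CCc1cc(OCc2ccccc2)cc(OCc2ccccc2)c1 | intermediate
5 | N-[2,4-bis(benzyloxy)-6-ethylbenzylidene]-N-methylmethanaminium chloride (aryl iminium salt, written as chloride, not isolated) | CCc1cc(OCc2ccccc2)cc(OCc2ccccc2)c1C=[N+](C)C.[Cl-] | intermediate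
6 | 2,4-bis(benzyloxy)-6-ethylbenzaldehyde | CCc1cc(OCc2ccccc2)cc(OCc2ccccc2)c1C=O | intermediate
7 | triacetic acid lactone (4-hydroxy-6-methyl-2H-pyran-2-one) | Cc1cc(O)cc(=O)o1 | starting material
8 | 4-(benzyloxy)-6-methyl-2H-pyran-2-one | Cc1cc(OCc2ccccc2)cc(=O)o1 | intermediate
9 | [4-(benzyloxy)-2-oxo-2H-pyran-6-yl]methyllithium (not isolated) | [Li]Cc1cc(OCc2ccccc2)cc(=O)o1 | intermediate
10 | 4-(benzyloxy)-6-{2-[2,4-bis(benzyloxy)-6-ethylphenyl]-2-hydroxyethyl}-2H-pyran-2-one (racemic) | CCc1cc(OCc2ccccc2)cc(OCc2ccccc2)c1C(O)Cc1cc(OCc2ccccc2)cc(=O)o1 | intermediate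
11 | 4-(benzyloxy)-6-{2-[2,4-bis(benzyloxy)-6-ethylphenyl]-2-oxoethyl}-2H-pyran-2-one | CCc1cc(OCc2ccccc2)cc(OCc2ccccc2)c1C(=O)Cc1cc(OCc2ccccc2)cc(=O)o1 | intermediate
12 | 3-methoxy-2-(trimethylsilyl)phenyl trifluoromethanesulfonate | COc1cccc(OS(=O)(=O)C(F)(F)F)c1[Si](C)(C)C | starting material
13 | 3-methoxybenzyne (1-methoxycyclohexa-1,3-dien-5-yne, not isolated) | COC1=CC=CC#C1 | intermediate
14 | cesium 7-[2,4-bis(benzyloxy)-6-ethylphenyl]-8-[4-(benzyloxy)-2-oxo-2H-pyran-6-yl]-5-methoxybicyclo[4.2.0]octa-1,3,5-trien-7-olate (transient, relative configuration of the two ring carbons undefined, not isolated) | CCc1cc(OCc2ccccc2)cc(OCc2ccccc2)c1C1([O-])C(c2cc(OCc3ccccc3)cc(=O)o2)c2cccc(OC)c21.[Cs+] | intermediate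
15 | 4-(benzyloxy)-6-{2-[2,4-bis(benzyloxy)-6-ethylbenzoyl]-3-methoxybenzyl}-2H-pyran-2-one | CCc1cc(OCc2ccccc2)cc(OCc2ccccc2)c1C(=O)c1c(OC)cccc1Cc1cc(OCc2ccccc2)cc(=O)o1 | intermediate
16 | 6-[2-(2-ethyl-4,6-dihydroxybenzoyl)-3-hydroxybenzyl]-4-hydroxy-2H-pyran-2-one (CNP0234555.0, achiral) | CCc1cc(O)cc(O)c1C(=O)c1c(O)cccc1Cc1cc(O)cc(=O)o1 | target

**Count**

Total steps: 8. Longest linear sequence: 7 steps (steps 1, 2, 3, 5, 6, 7, 8 from 3',5'-dihydroxyacetophenone); step 4 is a one-step side branch.

**Steps most likely to fail**

Step 7 (proposed new method). Several processes could divert it: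
- protonation of the aryl anion before it closes on the doubly ortho-flanked carbonyl, which would stop at simple α-arylation;
- O-arylation of the enolate;
- [4+2] cycloaddition of the aryne across the 2-pyranone diene with loss of CO2;
- a second arylation.

The fallback uses the established β-keto ester form of the same insertion and builds the pyranone afterwards. It sets out from aldehyde 6. Aldol addition of the lithium enolate of ethyl acetate (LiN(i-Pr)2, EtOAc, THF, −78 °C) would give ethyl 3-[2,4-bis(benzyloxy)-6-ethylphenyl]-3-hydroxypropanoate F1. Dess–Martin oxidation would then give the β-keto ester ethyl 3-[2,4-bis(benzyloxy)-6-ethylphenyl]-3-oxopropanoate F2. F2 belongs to the substrate class for which the CsF-mediated acyl-alkylation of arynes is known. With 12 and CsF in MeCN at 80 °C it should give ethyl {2-[2,4-bis(benzyloxy)-6-ethylbenzoyl]-3-methoxyphenyl}acetate F3, in which the same two ring-B bonds have been made. Claisen acylation of the dianion of methyl acetoacetate (NaH, then n-BuLi, THF, 0 °C, used in excess and kept cold) by ester F3 would give methyl 6-{2-[2,4-bis(benzyloxy)-6-ethylbenzoyl]-3-methoxyphenyl}-3,5-dioxohexanoate F4. DBU in toluene should lactonise F4 to 6-{2-[2,4-bis(benzyloxy)-6-ethylbenzoyl]-3-methoxybenzyl}-4-hydroxy-2H-pyran-2-one F5. F5 is deprotected under the conditions of step 8 and so comes back to the route at target 16.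

Step 8. Three processes are of concern:
- incomplete cleavage of the methyl ether once the carbonyl is tied up in a boron chelate with the freed ring-A phenoxide;
- Friedel–Crafts re-benzylation of the resorcinol ring or of pyranone C3 by escaping benzyl cations;
- acid-promoted cyclodehydration around the benzophenone.

The fallback separates the two kinds of ether and removes the benzyl groups without a Lewis acid. It sets out from 15. Hydrogenolysis (H2, 1 bar, Pd/C, EtOAc, rt, stopped at full debenzylation) would give 6-[2-(2-ethyl-4,6-dihydroxybenzoyl)-3-methoxybenzyl]-4-hydroxy-2H-pyran-2-one F6. In a separate operation BBr3 (CH2Cl2, −78 → 0 °C) would cleave the single remaining methyl ether, with no benzyl cations present, and the sequence comes back to the route at target 16.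

Step 5. Three processes are of concern:
- reversal of the aldol addition to the crowded, electron-rich aldehyde;
- E1cB loss of the benzylic alkoxide to the styrylpyranone on warming;
- competing lithiation at pyranone C3.

The fallback replaces the reversible addition by an irreversible acylation at the ketone oxidation level. It sets out from aldehyde 6. Pinnick oxidation (NaClO2, NaH2PO4, 2-methyl-2-butene, t-BuOH/H2O) would give 2,4-bis(benzyloxy)-6-ethylbenzoic acid F7. Oxalyl chloride with catalytic DMF in CH2Cl2 would give 2,4-bis(benzyloxy)-6-ethylbenzoyl chloride F8. Claisen-type acylation of two equivalents of the lithiated pyranone 9 (from 8, LiN(SiMe3)2, THF, −78 °C) by F8 should give ketone 11 directly; the second equivalent of 9 takes up the acidic proton of the product. The sequence comes back to the route at 11 and step 6 is not needed.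

**Further compounds**

F1 | step 7 | ethyl 3-[2,4-bis(benzyloxy)-6-ethylphenyl]-3-hydroxypropanoate (racemic) | CCOC(=O)CC(O)c1c(CC)cc(OCc2ccccc2)cc1OCc1ccccc1
F2 | step 7 | ethyl 3-[2,4-bis(benzyloxy)-6-ethylphenyl]-3-oxopropanoate | CCOC(=O)CC(=O)c1c(CC)cc(OCc2ccccc2)cc1OCc1ccccc1
F3 | step 7 | ethyl {2-[2,4-bis(benzyloxy)-6-ethylbenzoyl]-3-methoxyphenyl}acetate | CCOC(=O)Cc1cccc(OC)c1C(=O)c1c(CC)cc(OCc2ccccc2)cc1OCc1ccccc1
F4 | step 7 | methyl 6-{2-[2,4-bis(benzyloxy)-6-ethylbenzoyl]-3-methoxyphenyl}-3,5-dioxohexanoate | COC(=O)CC(=O)CC(=O)Cc1cccc(OC)c1C(=O)c1c(CC)cc(OCc2ccccc2)cc1OCc1ccccc1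
F5 | step 7 | 6-{2-[2,4-bis(benzyloxy)-6-ethylbenzoyl]-3-methoxybenzyl}-4-hydroxy-2H-pyran-2-one | CCc1cc(OCc2ccccc2)cc(OCc2ccccc2)c1C(=O)c1c(OC)cccc1Cc1cc(O)cc(=O)o1
F6 | step 8 | 6-[2-(2-ethyl-4,6-dihydroxybenzoyl)-3-methoxybenzyl]-4-hydroxy-2H-pyran-2-one | CCc1cc(O)cc(O)c1C(=O)c1c(OC)cccc1Cc1cc(O)cc(=O)o1
F7 | step 5 | 2,4-bis(benzyloxy)-6-ethylbenzoic acid | CCc1cc(OCc2ccccc2)cc(OCc2ccccc2)c1C(=O)O
F8 | step 5 | 2,4-bis(benzyloxy)-6-ethylbenzoyl chloride | CCc1cc(OCc2ccccc2)cc(OCc2ccccc2)c1C(=O)Cl
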